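The depside is cut at the aryl ester, and the plan rests on making hexasubstituted ring B by pyrone benzannulation. A fully substituted 2-pyrone (3,6-dimethyl, 4-methoxy, 5-carbomethoxy) provides ring B atoms C5, C6, C1 and C2; 1-(triisopropylsilyloxy)propyne provides C3 and C4. One operation forms C2–C3 and C4–C5, closes the carbocycle, expels CO2 and sets all six substituents. The step exploits the meta oxygen pair of ring B, C6–OMe and C4–O(acyl): each oxygen arrives on its own component, so the two are differentiated from the start. Ring A is then attached as a benzyl-protected acid and formylated last at C3', the only aromatic C–H left.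

Key step: step 4

Atom labels:
- Ring B: C1 (CO2Me), C2 (Me), C3 (Me), C4 (O-acyl), C5 (Me), C6 (OMe).
- Ring A: C1' (ester C=O), C2' (OH), C3' (CHO), C4' (OH), C5' (Me), C6' (Me).
- Pyrone atoms: O1, C2 (C=O), C3 to C6.

Remark: 2 and 14 are catalogue compounds and are taken as purchased. The target has no stereocentre; the stereocentres of the transient species 11 and 22 form racemic and vanish.

Step 1
Reactants: 1 methyl acetoacetate; 2 methylmalonyl dichloride
Product: 3 methyl 4-hydroxy-2,5-dimethyl-6-oxo-6H-pyran-3-carboxylate
Conditions: PhMe, 100 °C, N2 sweep (−HCl)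
Reagents that add atoms: none
Why: Double acylation of a β-keto ester by a malonyl dichloride (C-acylation at the active methylene, then lactonising O-acylation of the ketone enol) is an established 4-hydroxy-2-pyrone synthesis driven by loss of HCl, and the methyl group on the malonyl carbon blocks any second annulation at pyrone C3.

Step 2
Reactants: 3 methyl 4-hydroxy-2,5-dimethyl-6-oxo-6H-pyran-3-carboxylate
Product: 4 methyl 4-methoxy-2,5-dimethyl-6-oxo-6H-pyran-3-carboxylate
Conditions: Me2SO4, K2CO3, acetone, reflux
Reagents that add atoms: dimethyl sulfate COS(=O)(=O)OC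
Why: Williamson-type O-alkylation of the vinylogous acid with a hard methylating agent and K2CO3 should favour the 4-methoxy-2-pyrone over the 2-methoxy-4-pyrone and over C-methylation at the already substituted C3, and it must be driven to completion because residual acidic 3 would protonate the ynol ether in step 4.

Step 3
Reactants: 5 ethyl acetate; 6 dibromomethane
Product: 10 1-(triisopropylsilyloxy)prop-1-yne, via dibromomethyllithium 7 (not isolated), via lithium 1,1-dibromoprop-1-en-2-olate 8 (not isolated), via lithium prop-1-yn-1-olate 9 (not isolated)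
Conditions: 6, lithium 2,2,6,6-tetramethylpiperidide, THF, −78 °C; 5; LiN(SiMe3)2; n-BuLi, −78 °C → rt; i-Pr3SiOTf, −78 → 0 °C
Reagents that add atoms: triisopropylsilyl trifluoromethanesulfonate CC(C)[Si](C(C)C)(C(C)C)OS(=O)(=O)C(F)(F)F
Why: Kowalski ester homologation: 7 adds to the ester carbonyl, base-induced loss of ethoxide gives enolate 8, bromine–lithium exchange triggers loss of LiBr with a 1,2-methyl shift to ynolate 9 (the carbon of 6 becomes the methyl-bearing alkyne carbon), and the bulky silyl triflate is known to trap such ynolates on oxygen rather than on carbon.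

Step 4
Reactants: 4 methyl 4-methoxy-2,5-dimethyl-6-oxo-6H-pyran-3-carboxylate; 10 1-(triisopropylsilyloxy)prop-1-yne
Product: 12 methyl 2-methoxy-3,5,6-trimethyl-4-(triisopropylsilyloxy)benzoate, via bridged lactone adduct 11 (not isolated)
Conditions: 10 (3 equiv), PhMe (2 M), base-washed sealed tube, 135 °C
Reagents that add atoms: none
Why: The diene C3=C4–C5=C6 of 4, whose LUMO is lowered by the lactone carbonyl and the C5 ester, meets the high-lying HOMO of ynol ether 10 in an inverse-electron-demand Diels–Alder reaction that is concerted but asynchronous, the bond from the methyl-bearing alkyne carbon to pyrone C6 (ring B C2–C3) running ahead of the bond from the silyloxy-bearing carbon to pyrone C3 (ring B C4–C5). The 2-oxabicyclo[2.2.2]octadienone 11 cannot persist at this temperature and loses CO2 by retro-[4+2], which makes the sequence irreversible and delivers the arene without any oxidation step. The closest known chemistry is the benzannulation of 5-carboalkoxy-2-pyrones (coumalates) with ynamines, alkynyl ethers and ketene acetals, and triisopropylsilyl ynol ethers are known to tolerate prolonged heating above 100 °C in other benzannulations. Ring B is closed in an intermolecular [4+2] mode, four carbons coming from the pyrone and two from the alkyne. The two bridgehead stereocentres of 11 form as a racemate and are erased with the loss of CO2, so no stereocontrol is needed. The selectivity needed is regiochemical and is secured by matched polarity: C6 is β to the ester and the δ terminus of the dienoate, the 4-methoxy group pushes electron density onto C3 and C5 and so leaves C6 as the only strongly electrophilic terminus, and the alkyne carbon remote from oxygen is the nucleophilic one, which places C4–OSi between C3–Me and C5–Me.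

Step 5
Reactants: 12 methyl 2-methoxy-3,5,6-trimethyl-4-(triisopropylsilyloxy)benzoate
Product: 13 methyl 4-hydroxy-2-methoxy-3,5,6-trimethylbenzoate
Conditions: Bu4NF, AcOH, THF, 0 °C → rt
Reagents that add atoms: none
Why: Fluoride-induced desilylation of an aryl silyl ether is fast because phenoxide leaves readily from the pentacoordinate silicate, and the acetic acid buffer keeps the methyl ester and the methyl ether out of reach of basic fluoride.

Step 6
Reactants: 14 4,5-dimethylresorcinol
Product: 16 2,4-dihydroxy-5,6-dimethylbenzaldehyde, via aryl iminium chloride 15 (not isolated)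
Conditions: POCl3, DMF, MeCN, 0 °C → rt; then H2O, 50 °C
Reagents that add atoms: N,N-dimethylformamide CN(C)C=O; water O
Why: Vilsmeier–Haack formylation of a resorcinol goes para to one hydroxyl and ortho to the other, here at C6 of 14 rather than into the crowded C2 pocket between the two oxygens, as in the orcinol series, and water hydrolyses iminium salt 15 to the aldehyde.

Step 7
Reactants: 16 2,4-dihydroxy-5,6-dimethylbenzaldehyde
Product: 17 2,4-bis(benzyloxy)-5,6-dimethylbenzaldehyde
Conditions: BnBr (2.5 equiv), K2CO3, DMF, 60 °C
Reagents that add atoms: benzyl bromide BrCc1ccccc1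
Why: Double Williamson etherification, in which warm DMF and excess benzyl bromide are needed to alkylate the 2-hydroxyl that is hydrogen-bonded to the aldehyde.

Step 8
Reactants: 17 2,4-bis(benzyloxy)-5,6-dimethylbenzaldehyde
Product: 18 2,4-bis(benzyloxy)-5,6-dimethylbenzoic acid
Conditions: NaClO2, NaH2PO4, 2-methyl-2-butene, t-BuOH/THF/H2O, rt
Reagents that add atoms: sodium chlorite [Na+].[O-]Cl=O
Why: Pinnick oxidation converts even flanked aromatic aldehydes into acids under near-neutral conditions, the alkene scavenger removes HOCl before it can chlorinate the electron-rich C3–H, and benzyl ethers are inert.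

Step 9
Reactants: 18 2,4-bis(benzyloxy)-5,6-dimethylbenzoic acid; 13 methyl 4-hydroxy-2-methoxy-3,5,6-trimethylbenzoate
Product: 20 methyl 4-{[2,4-bis(benzyloxy)-5,6-dimethylbenzoyl]oxy}-2-methoxy-3,5,6-trimethylbenzoate, via aroyl trifluoroacetate 19 (not isolated)
Conditions: (CF3CO)2O (4 equiv), PhMe, 0 °C → rt
Reagents that add atoms: none
Why: Mixed-anhydride esterification with trifluoroacetic anhydride: the electron-rich, doubly ortho-substituted anhydride 19 ionises towards a slim, linear acylium ion that the phenol flanked by C3–Me and C5–Me can still reach, which is why this activation is the usual one for fully substituted depsides.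

Step 10
Reactants: 20 methyl 4-{[2,4-bis(benzyloxy)-5,6-dimethylbenzoyl]oxy}-2-methoxy-3,5,6-trimethylbenzoate
Product: 21 methyl 4-[(2,4-dihydroxy-5,6-dimethylbenzoyl)oxy]-2-methoxy-3,5,6-trimethylbenzoate
Conditions: H2 (1 atm), 10% Pd/C, EtOAc, rt
Reagents that add atoms: none
Why: Catalytic hydrogenolysis of aryl benzyl ethers is neutral and leaves both esters and C6–OMe untouched, whereas a boron trihalide would be drawn by chelation to the methoxy group ortho to the ring B ester, and no reducible aldehyde is present at this stage.

Step 11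
Reactants: 21 methyl 4-[(2,4-dihydroxy-5,6-dimethylbenzoyl)oxy]-2-methoxy-3,5,6-trimethylbenzoate
Product: 23 methyl 4-[(3-formyl-2,4-dihydroxy-5,6-dimethylbenzoyl)oxy]-2-methoxy-3,5,6-trimethylbenzoate, via chloro(methoxy)methyl arene 22 (not isolated)
Conditions: Cl2CHOMe, TiCl4, CH2Cl2, −20 → 0 °C; then 1 M aq HCl
Reagents that add atoms: dichloromethyl methyl ether COC(Cl)Cl; water O
Why: Rieche formylation: TiCl4 binds the ring A phenoxides and delivers the chloro(methoxy)carbenium ion to C3', the only unsubstituted aromatic position of 21 and one activated by both flanking hydroxyls, and aqueous work-up hydrolyses 22 to the aldehyde, a protocol long used on resorcylate esters and on depsidones with intact aryl ester links.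

Compound list
1 | methyl acetoacetate | COC(=O)CC(C)=O | starting material
2 | methylmalonyl dichloride | CC(C(=O)Cl)C(=O)Cl | starting material
3 | methyl 4-hydroxy-2,5-dimethyl-6-oxo-6H-pyran-3-carboxylate | O=C1OC(C)=C(C(=O)OC)C(O)=C1C | intermediate
4 | methyl 4-methoxy-2,5-dimethyl-6-oxo-6H-pyran-3-carboxylate | O=C1OC(C)=C(C(=O)OC)C(OC)=C1C | intermediate
5 | ethyl acetate | CCOC(C)=O | starting material
6 | dibromomethane | BrCBr | starting material
7 | dibromomethyllithium (not isolated) | [Li]C(Br)Br | intermediate
8 | lithium 1,1-dibromoprop-1-en-2-olate (not isolated) | CC([O-])=C(Br)Br.[Li+] | intermediate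
9 | lithium prop-1-yn-1-olate (not isolated) | CC#C[O-].[Li+] | intermediate
10 | 1-(triisopropylsilyloxy)prop-1-yne | CC#CO[Si](C(C)C)(C(C)C)C(C)C | intermediate
11 | methyl 5-methoxy-1,4,7-trimethyl-3-oxo-8-(triisopropylsilyloxy)-2-oxabicyclo[2.2.2]octa-5,7-diene-6-carboxylate (racemic, not isolated) | CC12OC(=O)C(C)(C(OC)=C1C(=O)OC)C(O[Si](C(C)C)(C(C)C)C(C)C)=C2C | intermediate
12 | methyl 2-methoxy-3,5,6-trimethyl-4-(triisopropylsilyloxy)benzoate | COC(=O)c1c(C)c(C)c(O[Si](C(C)C)(C(C)C)C(C)C)c(C)c1OC | intermediate
13 | methyl 4-hydroxy-2-methoxy-3,5,6-trimethylbenzoate | COC(=O)c1c(C)c(C)c(O)c(C)c1OC | intermediate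
14 | 4,5-dimethylresorcinol (4,5-dimethylbenzene-1,3-diol) | Cc1cc(O)cc(O)c1C | starting material
15 | (2,4-dihydroxy-5,6-dimethylbenzylidene)dimethyliminium chloride (not isolated) | C[N+](C)=Cc1c(O)cc(O)c(C)c1C.[Cl-] | intermediate
16 | 2,4-dihydroxy-5,6-dimethylbenzaldehyde | O=Cc1c(O)cc(O)c(C)c1C | intermediate
17 | 2,4-bis(benzyloxy)-5,6-dimethylbenzaldehyde | O=Cc1c(OCc2ccccc2)cc(OCc2ccccc2)c(C)c1C | intermediate
18 | 2,4-bis(benzyloxy)-5,6-dimethylbenzoic acid | OC(=O)c1c(OCc2ccccc2)cc(OCc2ccccc2)c(C)c1C | intermediate
19 | 2,4-bis(benzyloxy)-5,6-dimethylbenzoic trifluoroacetic anhydride (not isolated) | O=C(OC(=O)C(F)(F)F)c1c(OCc2ccccc2)cc(OCc2ccccc2)c(C)c1C | intermediate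
20 | methyl 4-{[2,4-bis(benzyloxy)-5,6-dimethylbenzoyl]oxy}-2-methoxy-3,5,6-trimethylbenzoate | COC(=O)c1c(C)c(C)c(OC(=O)c2c(C)c(C)c(OCc3ccccc3)cc2OCc2ccccc2)c(C)c1OC | intermediate
21 | methyl 4-[(2,4-dihydroxy-5,6-dimethylbenzoyl)oxy]-2-methoxy-3,5,6-trimethylbenzoate | COC(=O)c1c(C)c(C)c(OC(=O)c2c(C)c(C)c(O)cc2O)c(C)c1OC | intermediate
22 | methyl 4-({3-[chloro(methoxy)methyl]-2,4-dihydroxy-5,6-dimethylbenzoyl}oxy)-2-methoxy-3,5,6-trimethylbenzoate (racemic, not isolated) | COC(=O)c1c(C)c(C)c(OC(=O)c2c(C)c(C)c(O)c(C(Cl)OC)c2O)c(C)c1OC | intermediate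
23 | methyl 4-[(3-formyl-2,4-dihydroxy-5,6-dimethylbenzoyl)oxy]-2-methoxy-3,5,6-trimethylbenzoate (CNP0206150.0) | COC(=O)c1c(C)c(C)c(OC(=O)c2c(C)c(C)c(O)c(C=O)c2O)c(C)c1OC | target

Total steps: 11. Longest linear sequence: 7 steps (1, 2, 4, 5, 9, 10, 11).

Steps most likely to fail

Step 4.
- Risk: the cycloaddition may be too slow. Both diene termini carry methyl groups and the 4-methoxy group raises the diene LUMO. Thermal silyl migration, protonation by trace acid or oligomerisation of the ynol ether could therefore consume the dienophile first.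
- Fallback: this drops the cycloaddition and uses classical aromatic substitution, because ring B has the same 4,5-dimethylresorcinol skeleton as ring A. It sets out from 16. Nuclear C-methylation at C3 (MeI, KOH, MeOH, reflux) should give 2,4-dihydroxy-3,5,6-trimethylbenzaldehyde F1. Selective benzylation of the non-chelated 4-hydroxyl (BnBr, 1 equiv, K2CO3, acetone) should give 4-(benzyloxy)-2-hydroxy-3,5,6-trimethylbenzaldehyde F2. Pinnick oxidation of this fully substituted ring should give 4-(benzyloxy)-2-hydroxy-3,5,6-trimethylbenzoic acid F3. Exhaustive methylation of acid and phenol (MeI, K2CO3, DMF) should give methyl 4-(benzyloxy)-2-methoxy-3,5,6-trimethylbenzoate F4. Hydrogenolysis (H2, Pd/C) comes back to the route at 13 and replaces steps 1 to 5.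

Step 9.
- Risk: acyl transfer between two doubly ortho-flanked partners may stall. Trifluoroacetylation of the phenol and acid-induced loss of a benzyl group would then compete.
- Fallback: this activates the nucleophile instead of relying on an acidic medium, and sets out from 18 and 13. Oxalyl chloride with catalytic DMF in CH2Cl2 should convert 18 into 2,4-bis(benzyloxy)-5,6-dimethylbenzoyl chloride F5. NaH in THF should convert 13 into sodium 3-methoxy-4-(methoxycarbonyl)-2,5,6-trimethylphenolate F6. Combining the two at 0 °C to rt comes back to the route at 20.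

Step 11.
- Risk: the oxophilic Lewis acid may cleave the depside ester or demethylate C6–OMe by chelation. Substitution at the pocket between two oxygens may also stop short of completion.
- Fallback: this replaces the carbenium electrophile by phenoxide-directed hydroxymethylation followed by in situ hydride transfer (Casnati–Skattebøl ortho-formylation). It sets out from 21. MgCl2, Et3N and paraformaldehyde in MeCN at reflux should give the magnesium-bound methyl 4-{[2,4-dihydroxy-3-(hydroxymethyl)-5,6-dimethylbenzoyl]oxy}-2-methoxy-3,5,6-trimethylbenzoate F7. A second formaldehyde oxidises F7 in the same flask, and the fallback comes back to the route at 23.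

Further compounds
F1 | step 4 | 2,4-dihydroxy-3,5,6-trimethylbenzaldehyde | O=Cc1c(O)c(C)c(O)c(C)c1C
F2 | step 4 | 4-(benzyloxy)-2-hydroxy-3,5,6-trimethylbenzaldehyde | O=Cc1c(O)c(C)c(OCc2ccccc2)c(C)c1C
F3 | step 4 | 4-(benzyloxy)-2-hydroxy-3,5,6-trimethylbenzoic acid | OC(=O)c1c(O)c(C)c(OCc2ccccc2)c(C)c1C
F4 | step 4 | methyl 4-(benzyloxy)-2-methoxy-3,5,6-trimethylbenzoate | COC(=O)c1c(OC)c(C)c(OCc2ccccc2)c(C)c1C
F5 | step 9 | 2,4-bis(benzyloxy)-5,6-dimethylbenzoyl chloride | O=C(Cl)c1c(OCc2ccccc2)cc(OCc2ccccc2)c(C)c1C
F6 | step 9 | sodium 3-methoxy-4-(methoxycarbonyl)-2,5,6-trimethylphenolate | COC(=O)c1c(C)c(C)c([O-])c(C)c1OC.[Na+]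
F7 | step 11 | methyl 4-{[2,4-dihydroxy-3-(hydroxymethyl)-5,6-dimethylbenzoyl]oxy}-2-methoxy-3,5,6-trimethylbenzoate | COC(=O)c1c(C)c(C)c(OC(=O)c2c(C)c(C)c(O)c(CO)c2O)c(C)c1OC
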